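**Strategy.** The decalin is cut at its ring-fusion bond C5–C10 (drimane numbering), the one bond shared by rings A and B, together with C8–C9. The precursor is an acyclic (E)-2-alkyl-2-enal that already carries the protected arylmethyl group on C9, the future C10 methyl as a formyl group, and an (E,E)-diene on a 4,4-dimethyl tether. A catalytic enantioselective intramolecular Diels–Alder reaction closes both carbocycles in one operation, builds quaternary C10 and sets C5, C9 and C10. The formyl group, which activates the dienophile and favours the endo, trans-fused mode, is then reduced to methyl; the new alkene is moved to C7=C8, and the arene is formylated, sulfated and unmasked.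

Key step: step 9

Remarks:
- Terpenoid positions use drimane numbering (C11 is the benzylic carbon, C12 the methyl on C8, C15 the carbon on C10); β is the face of the C10 substituent.
- Assumption: the (S)-catalyst of step 9 is taken to expose the Re face of the enal α-carbon, by analogy with 2-substituted acroleins; if the sense proves opposite, the (R)-catalyst is used in the same way.
- The target is drawn as the free hydrogen sulfate; it is released from its sodium salt by cold acidification in the last operation.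

**Step 1**
Reactants: 1 3,4-bis(benzyloxy)benzaldehyde
Product: 3 3,4-bis(benzyloxy)phenol, via aryl formate 2 (not isolated)
Conditions: mCPBA, CH2Cl2, 0 → 25 °C; then K2CO3 (cat.), MeOH, 25 °C
Reagents that add atoms: mCPBA, OOC(=O)c1cccc(Cl)c1
Why: Baeyer–Villiger (Dakin-type) oxidation in which the electron-rich aryl group migrates to oxygen, followed by methanolysis of the formate.

**Step 2**
Reactants: 3 3,4-bis(benzyloxy)phenol
Product: 4 4-(allyloxy)-1,2-bis(benzyloxy)benzene
Conditions: allyl bromide, K2CO3, acetone, reflux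
Reagents that add atoms: allyl bromide, C=CCBr
Why: Williamson etherification of the phenoxide with an allylic bromide.

**Step 3**
Reactants: 4 4-(allyloxy)-1,2-bis(benzyloxy)benzene
Product: 5 2-allyl-4,5-bis(benzyloxy)phenol
Conditions: N,N-diethylaniline, 200 °C
Reagents that add atoms: none
Why: Aromatic Claisen rearrangement, which should go to the ortho position that is not flanked by a benzyloxy group.

**Step 4**
Reactants: 5 2-allyl-4,5-bis(benzyloxy)phenol
Product: 6 1-allyl-4,5-bis(benzyloxy)-2-(methoxymethoxy)benzene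
Conditions: MOMCl, iPr2NEt, CH2Cl2, 0 → 25 °C
Reagents that add atoms: chloromethyl methyl ether, COCCl
Why: O-alkylation to the MOM acetal, which protects the phenol and later directs ortho-lithiation.

**Step 5**
Reactants: 6 1-allyl-4,5-bis(benzyloxy)-2-(methoxymethoxy)benzene
Product: 7 (E)-4-[4,5-bis(benzyloxy)-2-(methoxymethoxy)phenyl]but-2-enal
Conditions: (E)-crotonaldehyde (5 equiv), second-generation Hoveyda–Grubbs catalyst RuCl2(H2IMes)(=CH-C6H4-2-OiPr) (5 mol %), CH2Cl2, 40 °C
Reagents that add atoms: (E)-crotonaldehyde, C/C=C/C=O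
Why: Olefin cross-metathesis of the terminal allyl group with the enal partner, E-selective, with loss of propene.

**Step 6**
Reactants: 7 (E)-4-[4,5-bis(benzyloxy)-2-(methoxymethoxy)phenyl]but-2-enal
Product: 8 (Z)-4-[4,5-bis(benzyloxy)-2-(methoxymethoxy)phenyl]-2-iodobut-2-enal
Conditions: I2, K2CO3, DMAP (20 mol %), THF/H2O, 25 °C
Reagents that add atoms: iodine, II
Why: α-Iodination of the enal by amine conjugate addition, enolate iodination and elimination, which should leave iodine cis to the β-substituent (Z).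

**Step 7**
Reactants: 9 2,2-dimethylpent-4-enal; 10 diethyl (E)-but-2-en-1-ylphosphonate
Product: 12 (5E,7E)-4,4-dimethylnona-1,5,7-triene, via lithiated phosphonate 11 (not isolated)
Conditions: n-BuLi, THF/DMPU, −78 °C; then 9, −78 → 25 °C
Reagents that add atoms: none
Why: Horner–Wadsworth–Emmons olefination of a non-enolisable hindered aldehyde with an allylic phosphonate anion, which should give the E geometry at the new double bond.

**Step 8**
Reactants: 12 (5E,7E)-4,4-dimethylnona-1,5,7-triene; 8 (Z)-4-[4,5-bis(benzyloxy)-2-(methoxymethoxy)phenyl]-2-iodobut-2-enal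
Product: 14 (E)-4-[4,5-bis(benzyloxy)-2-(methoxymethoxy)phenyl]-2-[(5E,7E)-4,4-dimethylnona-5,7-dien-1-yl]but-2-enal, via B-alkyl-9-BBN 13 (not isolated)
Conditions: 9-BBN, THF, 0 → 25 °C; then 8, Pd(dppf)Cl2 (5 mol %), AsPh3, Cs2CO3, DMF/H2O, 25 °C
Reagents that add atoms: none
Why: Chemoselective anti-Markovnikov hydroboration of the monosubstituted alkene, then B-alkyl Suzuki–Miyaura coupling with retention at the vinyl iodide, which places the chain cis to the arylmethyl group (E-enal).

**Step 9**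
Reactants: 14 (E)-4-[4,5-bis(benzyloxy)-2-(methoxymethoxy)phenyl]-2-[(5E,7E)-4,4-dimethylnona-5,7-dien-1-yl]but-2-enal
Product: 15 11-[4,5-bis(benzyloxy)-2-(methoxymethoxy)phenyl]drim-6-en-15-al (trans-fused; 5α-H, 8β-CH3, 9β-H with 9α-CH2Ar, 10β-CHO)
Conditions: (S)-3,3-diphenyl-1-(2-methylphenyl)tetrahydro-1H,3H-pyrrolo[1,2-c][1,3,2]oxazaborole (20 mol %), HN(SO2CF3)2 (18 mol %), CH2Cl2, −40 → 0 °C
Reagents that add atoms: none
Why: The protonated oxazaborolidine binds the formyl oxygen of 14 and lowers the enal LUMO, so that the tethered (E,E)-diene adds in a concerted, asynchronous (4+2) cycloaddition that forms C5–C10 and C8–C9 together; the closest known reaction type is the chiral oxazaborolidinium-catalysed type 1 intramolecular Diels–Alder reaction of trienals with 2-substituted enal dienophiles. Ring B closes as the six-membered cycloaddition ring and ring A closes at the same moment through the four-carbon C1–C4 tether in a chair-like tether-exo arrangement, C5–C10 being the shared fusion bond. C9 and C10 are fixed relative to each other by the E geometry of the enal (suprafacial addition puts H-9 cis to the formyl group and the arylmethyl group trans to it), C5 by the endo orientation of the coordinated formyl group, which forces the tether exo and so should give the trans ring fusion, and C8 by the E,E diene (methyl cis to the formyl group). The absolute sense comes from the catalyst, which should shield the Si face of C10 so that C5 bonds to its Re face. The step needs endo over exo and one π-face over the other; Lewis acid coordination of the formyl group, its rigid C–H···O contact in the catalyst complex and the gem-dimethyl tether, which favours the reactive fold, should secure them, while the trans relationship of formyl and arylmethyl groups keeps the arene away from the activated carbonyl.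

**Step 10**
Reactants: 15 11-[4,5-bis(benzyloxy)-2-(methoxymethoxy)phenyl]drim-6-en-15-al
Product: 17 11-[4,5-bis(benzyloxy)-2-(methoxymethoxy)phenyl]drim-6-ene (5α-H, 8β-CH3, 9β-H, 10β-CH3), via hydrazone 16 (not isolated)
Conditions: N2H4·H2O, EtOH, 80 °C; then KOtBu, DMSO, 25 → 60 °C
Reagents that add atoms: none
Why: Wolff–Kishner reduction through the hydrazone under low-temperature base conditions; the quaternary α-carbon excludes epimerisation and the ethers are base-stable.

**Step 11**
Reactants: 17 11-[4,5-bis(benzyloxy)-2-(methoxymethoxy)phenyl]drim-6-ene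
Product: 18 11-[4,5-bis(benzyloxy)-2-(methoxymethoxy)phenyl]drim-7-ene (5α-H, 9β-H, 10β-CH3)
Conditions: RuHCl(CO)(PPh3)3 (10 mol %), toluene, 110 °C
Reagents that add atoms: none
Why: Metal hydride-catalysed double-bond migration (insertion on the open α face, β-hydride elimination of H-8α), driven by relief of the 8β-CH3/10β-CH3 diaxial strain; it should stop at the trisubstituted C7=C8 alkene because onward migration would need a tertiary Ru–C8 bond syn to H-9, which lies on the hindered β face.

**Step 12**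
Reactants: 18 11-[4,5-bis(benzyloxy)-2-(methoxymethoxy)phenyl]drim-7-ene
Product: 21 11-[4,5-bis(benzyloxy)-3-formyl-2-hydroxyphenyl]drim-7-ene, via aryllithium 19 (not isolated), via MOM-protected aldehyde 20 (not isolated)
Conditions: n-BuLi, TMEDA, THF, −78 → 0 °C; DMF, −78 → 25 °C; then 2 M HCl, THF, 40 °C
Reagents that add atoms: N,N-dimethylformamide, CN(C)C=O
Why: Directed ortho-metalation at the position between the OMOM and OBn groups, formylation with DMF, and acid work-up that should cleave the chelation-labile ortho-formyl MOM ether.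

**Step 13**
Reactants: 21 11-[4,5-bis(benzyloxy)-3-formyl-2-hydroxyphenyl]drim-7-ene
Product: 23 sodium 3,4-bis(benzyloxy)-2-formyl-6-(drim-7-en-11-yl)phenyl sulfate, via pyridinium sulfate 22 (not isolated)
Conditions: SO3·pyridine (5 equiv), pyridine, 60 °C; then aq. NaHCO3
Reagents that add atoms: sulfur trioxide–pyridine complex, [O-]S(=O)(=O)[n+]1ccccc1; sodium hydrogen carbonate, [Na+].OC([O-])=O
Why: O-sulfation of the only free phenol with the SO3·pyridine complex, then cation exchange to the sodium salt.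

**Step 14**
Reactants: 23 sodium 3,4-bis(benzyloxy)-2-formyl-6-(drim-7-en-11-yl)phenyl sulfate
Product: 25 2-formyl-3,4-dihydroxy-6-{[(1R,4aS,8aS)-2,5,5,8a-tetramethyl-1,4,4a,5,6,7,8,8a-octahydronaphthalen-1-yl]methyl}phenyl hydrogen sulfate, via debenzylated sodium salt 24 (not isolated)
Conditions: H2 (1 atm), Pd/C, EtOAc/MeOH, 25 °C; then HCl (1.0 equiv), H2O, 0 °C
Reagents that add atoms: none
Why: Hydrogenolysis of the two aryl benzyl ethers, which the hindered trisubstituted alkene, the hydrogen-bonded formyl group and the aryl sulfate should survive, then protonation of the sulfate.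

**Compound list**

1 | 3,4-bis(benzyloxy)benzaldehyde | O=Cc1ccc(OCc2ccccc2)c(OCc2ccccc2)c1 | starting material
2 | 3,4-bis(benzyloxy)phenyl formate | O=COc1ccc(OCc2ccccc2)c(OCc2ccccc2)c1 | intermediate
3 | 3,4-bis(benzyloxy)phenol | Oc1ccc(OCc2ccccc2)c(OCc2ccccc2)c1 | intermediate
4 | 4-(allyloxy)-1,2-bis(benzyloxy)benzene | C=CCOc1ccc(OCc2ccccc2)c(OCc2ccccc2)c1 | intermediate
5 | 2-allyl-4,5-bis(benzyloxy)phenol | C=CCc1cc(OCc2ccccc2)c(OCc2ccccc2)cc1O | intermediate
6 | 1-allyl-4,5-bis(benzyloxy)-2-(methoxymethoxy)benzene | C=CCc1cc(OCc2ccccc2)c(OCc2ccccc2)cc1OCOC | intermediate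
7 | (E)-4-[4,5-bis(benzyloxy)-2-(methoxymethoxy)phenyl]but-2-enal | O=C/C=C/Cc1cc(OCc2ccccc2)c(OCc2ccccc2)cc1OCOC | intermediate
8 | (Z)-4-[4,5-bis(benzyloxy)-2-(methoxymethoxy)phenyl]-2-iodobut-2-enal | O=C/C(I)=C/Cc1cc(OCc2ccccc2)c(OCc2ccccc2)cc1OCOC | intermediate
9 | 2,2-dimethylpent-4-enal | C=CCC(C)(C)C=O | starting material
10 | diethyl (E)-but-2-en-1-ylphosphonate | C/C=C/CP(=O)(OCC)OCC | starting material
11 | α-lithiated diethyl (E)-but-2-en-1-ylphosphonate | [Li+].C/C=C/[CH-]P(=O)(OCC)OCC | intermediate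
12 | (5E,7E)-4,4-dimethylnona-1,5,7-triene | C=CCC(C)(C)/C=C/C=C/C | intermediate
13 | 9-[(5E,7E)-4,4-dimethylnona-5,7-dien-1-yl]-9-borabicyclo[3.3.1]nonane | C/C=C/C=C/C(C)(C)CCCB1C2CCCC1CCC2 | intermediate
14 | (E)-4-[4,5-bis(benzyloxy)-2-(methoxymethoxy)phenyl]-2-[(5E,7E)-4,4-dimethylnona-5,7-dien-1-yl]but-2-enal | O=C/C(CCCC(C)(C)/C=C/C=C/C)=C/Cc1cc(OCc2ccccc2)c(OCc2ccccc2)cc1OCOC | intermediate
15 | 11-[4,5-bis(benzyloxy)-2-(methoxymethoxy)phenyl]drim-6-en-15-al (5α-H, 8β-CH3, 9β-H, 10β-CHO) | C[C@H]1C=C[C@H]2C(C)(C)CCC[C@]2(C=O)[C@@H]1Cc1cc(OCc2ccccc2)c(OCc2ccccc2)cc1OCOC | intermediate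
16 | (E)-hydrazone of 15 | C[C@H]1C=C[C@H]2C(C)(C)CCC[C@]2(/C=N/N)[C@@H]1Cc1cc(OCc2ccccc2)c(OCc2ccccc2)cc1OCOC | intermediate
17 | 11-[4,5-bis(benzyloxy)-2-(methoxymethoxy)phenyl]drim-6-ene (5α-H, 8β-CH3, 9β-H, 10β-CH3) | C[C@H]1C=C[C@H]2C(C)(C)CCC[C@]2(C)[C@@H]1Cc1cc(OCc2ccccc2)c(OCc2ccccc2)cc1OCOC | intermediate
18 | 11-[4,5-bis(benzyloxy)-2-(methoxymethoxy)phenyl]drim-7-ene (5α-H, 9β-H, 10β-CH3) | CC1=CC[C@H]2C(C)(C)CCC[C@]2(C)[C@@H]1Cc1cc(OCc2ccccc2)c(OCc2ccccc2)cc1OCOC | intermediate
19 | 3-lithio derivative of 18 (lithium between the OMOM and OBn groups) | CC1=CC[C@H]2C(C)(C)CCC[C@]2(C)[C@@H]1Cc1cc(OCc2ccccc2)c(OCc2ccccc2)c([Li])c1OCOC | intermediate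
20 | 11-[4,5-bis(benzyloxy)-3-formyl-2-(methoxymethoxy)phenyl]drim-7-ene | CC1=CC[C@H]2C(C)(C)CCC[C@]2(C)[C@@H]1Cc1cc(OCc2ccccc2)c(OCc2ccccc2)c(C=O)c1OCOC | intermediate
21 | 11-[4,5-bis(benzyloxy)-3-formyl-2-hydroxyphenyl]drim-7-ene | CC1=CC[C@H]2C(C)(C)CCC[C@]2(C)[C@@H]1Cc1cc(OCc2ccccc2)c(OCc2ccccc2)c(C=O)c1O | intermediate
22 | pyridinium 3,4-bis(benzyloxy)-2-formyl-6-(drim-7-en-11-yl)phenyl sulfate | CC1=CC[C@H]2C(C)(C)CCC[C@]2(C)[C@@H]1Cc1cc(OCc2ccccc2)c(OCc2ccccc2)c(C=O)c1OS(=O)(=O)[O-].c1cc[nH+]cc1 | intermediate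
23 | sodium 3,4-bis(benzyloxy)-2-formyl-6-(drim-7-en-11-yl)phenyl sulfate | CC1=CC[C@H]2C(C)(C)CCC[C@]2(C)[C@@H]1Cc1cc(OCc2ccccc2)c(OCc2ccccc2)c(C=O)c1OS(=O)(=O)[O-].[Na+] | intermediate
24 | sodium 2-formyl-3,4-dihydroxy-6-(drim-7-en-11-yl)phenyl sulfate | CC1=CC[C@H]2C(C)(C)CCC[C@]2(C)[C@@H]1Cc1cc(O)c(O)c(C=O)c1OS(=O)(=O)[O-].[Na+] | intermediate
25 | 2-formyl-3,4-dihydroxy-6-{[(1R,4aS,8aS)-2,5,5,8a-tetramethyl-1,4,4a,5,6,7,8,8a-octahydronaphthalen-1-yl]methyl}phenyl hydrogen sulfate | CC1=CC[C@H]2C(C)(C)CCC[C@]2(C)[C@@H]1Cc1cc(O)c(O)c(C=O)c1OS(=O)(=O)O | target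

**Totals.** Total step count: 14. Longest linear sequence: 13 steps (1 to 25 through steps 1–6 and 8–14); step 7 is the second branch.

**Steps most likely to fail**

1. Step 9. The hindered trisubstituted enal may turn over too slowly on the chiral Lewis acid, or π-facial selectivity may erode through an uncatalysed or exo pathway. Fallback, from 14 back to 15: Me2AlCl (1.1 equiv), CH2Cl2, −78 → −20 °C should give the racemic endo adduct, that is 15 together with ent-adduct F1. Condensation with (1R,2R)-N,N′-dimethyl-1,2-diphenylethane-1,2-diamine (molecular sieves, Et2O) converts the pair into imidazolidine F2 (from 15) and imidazolidine F3 (from F1), which are diastereomers and are separated by chromatography or crystallisation. Mild hydrolysis of F2 (0.5 M HCl, Et2O/H2O, 0 °C) returns enantiopure 15.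

2. Step 11. Double-bond migration may stall, or walk into the C5=C6 or exocyclic positions. Fallback, from 17 back to 18: mCPBA/NaHCO3 in CH2Cl2 should epoxidise the less hindered α face to epoxide F4. Diethylaluminium 2,2,6,6-tetramethylpiperidide, Et2Al(NC9H18), in toluene at 0 °C removes the syn H-8 and opens the epoxide to allylic alcohol F5. NaH, CS2 and MeI give xanthate F6. Bu3SnH/AIBN in toluene at 80 °C (Barton–McCombie deoxygenation) should deliver hydrogen to the less hindered C6 terminus of the allyl radical and give 18.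

3. Step 14. Over-reduction during hydrogenolysis may saturate C7=C8 or reduce the formyl group. Fallback, from 21 back to 24: BCl3 with pentamethylbenzene in CH2Cl2 at −78 °C removes both benzyl groups without hydrogen and gives triol F7. PhB(OH)2 (toluene/THF, molecular sieves) masks the catechol as phenylboronate F8 and leaves only the phenol between the formyl and arylmethyl groups free. SO3·pyridine in pyridine, then aqueous NaHCO3/MeOH, sulfates that phenol and hydrolyses the boronate to sodium salt 24, which is acidified as in step 14.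

**Further compounds**

F1 | step 9 | enantiomer of 15 | C[C@@H]1C=C[C@@H]2C(C)(C)CCC[C@@]2(C=O)[C@H]1Cc1cc(OCc2ccccc2)c(OCc2ccccc2)cc1OCOC
F2 | step 9 | (4R,5R)-1,3-dimethyl-4,5-diphenylimidazolidine formed at the formyl carbon of 15 | C[C@H]1C=C[C@H]2C(C)(C)CCC[C@]2(C3N(C)[C@H](c4ccccc4)[C@@H](c4ccccc4)N3C)[C@@H]1Cc1cc(OCc2ccccc2)c(OCc2ccccc2)cc1OCOC
F3 | step 9 | (4R,5R)-1,3-dimethyl-4,5-diphenylimidazolidine formed at the formyl carbon of F1 | C[C@@H]1C=C[C@@H]2C(C)(C)CCC[C@@]2(C3N(C)[C@H](c4ccccc4)[C@@H](c4ccccc4)N3C)[C@H]1Cc1cc(OCc2ccccc2)c(OCc2ccccc2)cc1OCOC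
F4 | step 11 | 6α,7α-epoxide of 17 | C[C@H]1[C@@H]3O[C@@H]3[C@H]2C(C)(C)CCC[C@]2(C)[C@@H]1Cc1cc(OCc2ccccc2)c(OCc2ccccc2)cc1OCOC
F5 | step 11 | 11-[4,5-bis(benzyloxy)-2-(methoxymethoxy)phenyl]drim-7-en-6α-ol | CC1=C[C@H](O)[C@H]2C(C)(C)CCC[C@]2(C)[C@@H]1Cc1cc(OCc2ccccc2)c(OCc2ccccc2)cc1OCOC
F6 | step 11 | O-(6α) S-methyl dithiocarbonate of F5 | CC1=C[C@H](OC(=S)SC)[C@H]2C(C)(C)CCC[C@]2(C)[C@@H]1Cc1cc(OCc2ccccc2)c(OCc2ccccc2)cc1OCOC
F7 | step 14 | 11-(3-formyl-2,4,5-trihydroxyphenyl)drim-7-ene | CC1=CC[C@H]2C(C)(C)CCC[C@]2(C)[C@@H]1Cc1cc(O)c(O)c(C=O)c1O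
F8 | step 14 | cyclic phenylboronate of the catechol of F7 | CC1=CC[C@H]2C(C)(C)CCC[C@]2(C)[C@@H]1Cc1cc3OB(c4ccccc4)Oc3c(C=O)c1O
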